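Per minute, the amber run makes Q on average at 0.0636 M/min up to 3.3 min and the blue run on average at 0.0263 M/min up to 7.5 min. Both have then made about the same Q (0.210 M and 0.197 M), so I take G as about level in the two and read the difference against J.

common to all: G 0.800 M

|  | J | time |
|---|---|---|
| amber | 2.40 M |  |
| blue | 1.20 M |  |
| violet | 0.520 M | 16 min |

- amber run (time / min: [Q] / M): 0.57: 0.050; 1.7: 0.124; 3.3: 0.210; 5.3: 0.297; 7.5: 0.373; 10: 0.435; 13: 0.488; 16: 0.537
- blue run (time / min: [Q] / M): 0.57: 0.016; 1.7: 0.058; 3.3: 0.101; 5.3: 0.157; 7.5: 0.197; 10: 0.240; 13: 0.279; 16: 0.319

(readings scatter by 0.004 M)

- Overall: G + J -> Q.
- Constant volume, constant temperature.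
- What is held in complexes is read along with the free species.
- "The second partner" is J.
- An order is taken over about fifteen percent of the charge, up and down.

- the exponent of [J] in the starting rate at the charge of the amber run (at the point where two percent of the G have become Q)
- Q in the violet run at 16 min, as a share of the G charged

I carry one quantity from these two runs. A first round, with J taken at its charge, gives an exponent of

ln(rate ratio) / ln(J ratio) = 1.28

Then I put J back at an estimate of its mean over the stretch, the charge less half the Q made, which is 2.29 M in amber and 1.10 M in blue. That gives 1.21 for the pair order, the exponent of J between two runs with G allowed for.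

By the overall equation J is the limiting reagent in the violet run, with less of it charged than G. I scale violet from blue's first stretch, taking the rate as proportional to G and to J raised to the pair order.

Main step alone, G and J held at their charge:

Q = 0.194 M

Add the fall of G and J, putting that Q back into the mean levels, then going round once more:

Q = 0.133 M, then 0.151 M, middle 0.142 M

Add the rest, which I can read but not name: over its full 16 min, blue's scaled rate stands at 0.890 of its first stretch. So I rebase on the whole blue run, which covers the same time as violet, starting from the middle value:

Q = 0.132 M, then 0.135 M

I commit to 1.21 for the exponent, taking the pair order for it, and 16.8 % for violet.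

The forecast says 1.3 and 14.5 %, noting that “the local value at 2.4 M could be slightly lower”. Its exponent is higher than mine and its share lower.

The flask gives 1.1 for the exponent and 16.9 % for violet.

    G + 2 J → Q + J (0.4302 /M²/min)
    2 G → Ja (0.02088 /M/min)
    2 J ⇌ J2, settled at all times (3.930 /M)

Where each run has made the Q that is two percent of the amber G charge, the blue run goes at 0.45 of the amber rate, 0.036 M/min against 0.081 M/min. Reckoned as before between blue and violet over 16 min, with violet's result as its mean rate, the pair order comes to 1.20.

The runs are simulated on assumed constants; noise was put on by code.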